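**Strategy**

The route rests on reading the two groups that flank the biaryl axis, the C8 hydroxyl of the isoquinoline and the C2' methyl of the naphthalene, as the remains of an ester bridge C8–O–C(=O)–C2'. The ester of 1,3-dimethylisoquinolin-8-ol with a 1-bromo-2-naphthoic acid is closed by palladium-catalysed intramolecular C–H arylation: one operation forms the hindered C7–C1' bond at the only position the tether can reach and gives a six-membered, configurationally labile biaryl lactone. Reductive opening with a chiral borane reagent then fixes the axis, and the liberated CH2OH group is reduced to the C2' methyl.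

Key step: step 10

Numbering: isoquinoline atoms are unprimed (C1 and C3 carry the methyl groups, C8 the hydroxyl, C7 the axis); naphthalene atoms are primed (C1' at the axis, C2' methyl, C4' OMe, C5' OH, C8a' the ring-fusion carbon next to C1').

Assumption: the SMILES string gives no descriptor for the C7–C1' axis, which should be configurationally stable (ortho OH, ortho CH3 and the peri-fused ring). ent-Dioncophylleine A is taken as the M atropisomer; the hand of the oxazaborolidine in step 11 decides between this and the P form. Axial descriptors are given in the names because the SMILES strings do not carry them.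

**Route**

Step 1
Reactants: 1 2',6'-dihydroxyacetophenone
Product: 2 2-acetyl-3-hydroxyphenyl trifluoromethanesulfonate
Conditions: Tf2O (1.05 equiv), pyridine, CH2Cl2, −78 °C → 0 °C
Reagents that add atoms: trifluoromethanesulfonic anhydride, O=S(=O)(OS(=O)(=O)C(F)(F)F)C(F)(F)F
Why: O-sulfonylation of a phenol; after the first triflation the ring is deactivated and the remaining hydroxyl is locked in a hydrogen bond to the acetyl carbonyl, so one equivalent of Tf2O at low temperature should stop at the monotriflate.

Step 2
Reactants: 2 2-acetyl-3-hydroxyphenyl trifluoromethanesulfonate; 3 propyne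
Product: 4 1-[2-hydroxy-6-(prop-1-yn-1-yl)phenyl]ethan-1-one
Conditions: PdCl2(PPh3)2 (3 mol %), CuI (6 mol %), Et3N, DMF, 50 °C, sealed vessel
Reagents that add atoms: none
Why: Sonogashira coupling; the triflate is activated towards oxidative addition by the ortho acetyl group and the hydrogen-bonded phenol needs no protection.

Step 3
Reactants: 4 1-[2-hydroxy-6-(prop-1-yn-1-yl)phenyl]ethan-1-one
Product: 6 1,3-dimethylisoquinolin-8-ol, via ketimine 5 (not isolated)
Conditions: NH3 (7 M in MeOH), AgNO3 (10 mol %), sealed tube, 80 °C
Reagents that add atoms: ammonia, N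
Why: Condensation with ammonia gives the N–H ketimine 5, stabilised by the hydrogen bond to the ortho hydroxyl, and its nitrogen adds 6-endo-dig to the silver-activated alkyne; a proton shift gives the aromatic isoquinoline (imine–alkyne cycloisomerisation).

Step 4
Reactants: 7 5-(benzyloxy)-2-bromobenzaldehyde; 8 diethyl succinate
Product: 9 (E)-4-[5-(benzyloxy)-2-bromophenyl]-3-(ethoxycarbonyl)but-3-enoic acid
Conditions: KOtBu (1.2 equiv), tBuOH, reflux; then aq. HCl
Reagents that add atoms: none
Why: Stobbe condensation: the succinate enolate adds to the aldehyde, the alkoxide lactonises to a paraconic ester, and base-induced ring opening gives the half-ester with the aryl group cis to CH2CO2H (E), the geometry needed for ring closure in step 5.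

Step 5
Reactants: 9 (E)-4-[5-(benzyloxy)-2-bromophenyl]-3-(ethoxycarbonyl)but-3-enoic acid
Product: 10 ethyl 4-acetoxy-5-(benzyloxy)-8-bromo-2-naphthoate
Conditions: Ac2O, NaOAc, 140 °C
Reagents that add atoms: acetic anhydride, CC(=O)OC(C)=O
Why: The mixed anhydride of 9 acylates the ring intramolecularly (Friedel–Crafts acylation); the bromine occupies the other ortho position, so closure must take place next to the benzyloxy group, which gives the 4,5-dioxygenated naphthalene, and the naphthol formed is acetylated in the flask.

Step 6
Reactants: 10 ethyl 4-acetoxy-5-(benzyloxy)-8-bromo-2-naphthoate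
Product: 12 ethyl 5-(benzyloxy)-4-hydroxy-2-naphthoate, via bromonaphthol 11 (not isolated)
Conditions: K2CO3 (0.1 equiv), EtOH, rt; then DMF, Pd(OAc)2 (5 mol %), PPh3 (20 mol %), HCO2H (3 equiv), Et3N (4 equiv), 80 °C
Reagents that add atoms: none
Why: Base-catalysed transesterification removes the aryl acetate, and homogeneous palladium-catalysed transfer hydrodehalogenation with formate (oxidative addition, formate-to-hydride exchange with loss of CO2, reductive elimination) removes the blocking bromine without touching the benzyl ether, which hydrogenation over Pd/C would cleave.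

Step 7
Reactants: 12 ethyl 5-(benzyloxy)-4-hydroxy-2-naphthoate
Product: 13 ethyl 5-(benzyloxy)-1-bromo-4-hydroxy-2-naphthoate
Conditions: NBS (1.0 equiv), MeCN, −20 °C → 0 °C
Reagents that add atoms: N-bromosuccinimide, O=C1CCC(=O)N1Br
Why: Electrophilic aromatic bromination of a 1-naphthol: the free C4 hydroxyl directs to its para position C1, an α-position of the naphthalene, in preference to C3 between OH and ester (the same preference turns 3-hydroxybenzaldehyde into 2-bromo-5-hydroxybenzaldehyde), the benzyloxy ring is the less activated one, and low temperature with one equivalent of NBS guards against dibromination and quinone formation.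

Step 8
Reactants: 13 ethyl 5-(benzyloxy)-1-bromo-4-hydroxy-2-naphthoate
Product: 15 5-(benzyloxy)-1-bromo-4-methoxy-2-naphthoic acid, via ethyl ester 14 (not isolated)
Conditions: MeI, K2CO3, DMF, 40 °C; then NaOH (aq.), MeOH, 60 °C; then aq. HCl
Reagents that add atoms: iodomethane, CI; sodium hydroxide, [Na+].[OH-]
Why: Williamson O-methylation of the naphthol followed by saponification of the ethyl ester in the same flask; bromide, benzyl ether and methyl ether are inert to both stages.

Step 9
Reactants: 15 5-(benzyloxy)-1-bromo-4-methoxy-2-naphthoic acid; 6 1,3-dimethylisoquinolin-8-ol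
Product: 17 1,3-dimethylisoquinolin-8-yl 5-(benzyloxy)-1-bromo-4-methoxy-2-naphthoate, via acid chloride 16 (not isolated)
Conditions: (COCl)2, DMF (cat.), CH2Cl2, 0 °C → rt, evaporate; then 6, Et3N, DMAP (cat.), CH2Cl2, rt
Reagents that add atoms: oxalyl chloride, O=C(Cl)C(=O)Cl (chlorine of 16 only)
Why: Acyl chloride formation followed by DMAP-catalysed O-acylation of the phenol; the ring nitrogen, flanked by two methyl groups, is a poor competitor and any N-acyl species would pass the acyl group on to the phenoxide.

Step 10
Reactants: 17 1,3-dimethylisoquinolin-8-yl 5-(benzyloxy)-1-bromo-4-methoxy-2-naphthoate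
Product: 18 bridged biaryl lactone (isoquinoline C7 bonded to naphthalene C1'; C8–O–C(=O)–C2' bridge; 5'-benzyloxy, 4'-methoxy, 1,3-dimethyl)
Conditions: Pd(OAc)2 (10 mol %), PPh3 (20 mol %), NaOAc (2 equiv), DMA, 130 °C
Reagents that add atoms: none
Why: Zerovalent palladium formed from Pd(OAc)2 and PPh3 inserts into the C1'–Br bond, the aryl–palladium species palladates C7–H of the isoquinoline by acetate-assisted concerted metalation–deprotonation through the s-cis ester conformer, and reductive elimination from the seven-membered palladacycle forms the C7–C1' bond. The closest known reaction type is the intramolecular direct arylation of aryl 2-halobenzoates to benzo[c]chromen-6-ones (the biaryl lactone method). One ring closes, the six-membered pyranone ring C7–C1'–C2'–C(=O)–O–C8, and it closes in the C–C bond-forming reductive elimination (formally a 6-exo attack of the tethered aryl–palladium on the isoquinoline carbocycle). No stereocentre is created: the lactone is helically twisted, but its two helimers should interconvert quickly at room temperature because only C6–H and the peri C8'–H meet across the bridged axis, and this lability is what step 11 needs. The step needs site selectivity on the isoquinoline, and the bridge secures it, since C8 has only C7 and the ring-fusion carbon C8a as neighbours and no other C–H bond lies within reach of a six-membered closure; the nitrogen is shielded by the C1 and C3 methyl groups and should not bind the catalyst strongly.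

Step 11
Reactants: 18 bridged biaryl lactone
Product: 19 (P)-7-[5-(benzyloxy)-2-(hydroxymethyl)-4-methoxynaphthalen-1-yl]-1,3-dimethylisoquinolin-8-ol
Conditions: 2-methyl-CBS-oxazaborolidine (1.5 equiv, enantiomer chosen to give 19), BH3·THF (4 equiv), THF, 0 °C → rt; then MeOH, 50 °C
Reagents that add atoms: none
Why: Atroposelective reductive ring cleavage under dynamic kinetic resolution (CBS reduction of a biaryl lactone): the oxazaborolidine-activated borane should reduce one of the rapidly interconverting helimers of 18 faster, and once the bridge is broken the axis is configurationally stable; the route is written for the catalyst enantiomer that leads to the P alcohol, the excess borane covers complexation by the isoquinoline nitrogen, and P in 19 and 20 corresponds to M in 21 only because CH2OH and CH2Cl outrank C8a' in the sequence rules whereas CH3 does not.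

Step 12
Reactants: 19 (P)-7-[5-(benzyloxy)-2-(hydroxymethyl)-4-methoxynaphthalen-1-yl]-1,3-dimethylisoquinolin-8-ol
Product: 20 (P)-7-[5-(benzyloxy)-2-(chloromethyl)-4-methoxynaphthalen-1-yl]-1,3-dimethylisoquinolin-8-ol, kept as its hydrochloride
Conditions: SOCl2 (1.5 equiv), CH2Cl2, 0 °C → rt; evaporate, no basic work-up
Reagents that add atoms: thionyl chloride, O=S(Cl)Cl
Why: Chlorodehydroxylation of the benzylic alcohol through its chlorosulfite; the hydrogen chloride formed protonates the isoquinoline nitrogen, so no phenoxide can arise to displace the chloride intramolecularly, the phenol itself does not react with SOCl2 without base, and the axis is untouched.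

Step 13
Reactants: 20 (P)-7-[5-(benzyloxy)-2-(chloromethyl)-4-methoxynaphthalen-1-yl]-1,3-dimethylisoquinolin-8-ol (hydrochloride)
Product: 21 ent-dioncophylleine A, (M)-7-(5-hydroxy-4-methoxy-2-methylnaphthalen-1-yl)-1,3-dimethylisoquinolin-8-ol
Conditions: H2 (1 atm), 10% Pd/C, MeOH/EtOAc, rt; then aq. NaHCO3
Reagents that add atoms: none
Why: Catalytic hydrogenolysis cleaves the naphthylmethyl C–Cl bond and the benzyl ether in one operation while the protonated nitrogen neither poisons the catalyst nor allows cyclisation; the isoquinoline ring should resist hydrogenation at 1 atm and room temperature, and the tri-ortho-substituted axis does not rotate under these conditions.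

**Compound list**

1 | 2',6'-dihydroxyacetophenone | CC(=O)c1c(O)cccc1O | starting material
2 | 2-acetyl-3-hydroxyphenyl trifluoromethanesulfonate | CC(=O)c1c(O)cccc1OS(=O)(=O)C(F)(F)F | intermediate
3 | propyne | CC#C | starting material
4 | 1-[2-hydroxy-6-(prop-1-yn-1-yl)phenyl]ethan-1-one | CC#Cc1cccc(O)c1C(C)=O | intermediate
5 | 2-(1-iminoethyl)-3-(prop-1-yn-1-yl)phenol (ketimine, not isolated) | CC#Cc1cccc(O)c1C(C)=N | intermediate
6 | 1,3-dimethylisoquinolin-8-ol | Cc1cc2cccc(O)c2c(C)n1 | intermediate
7 | 5-(benzyloxy)-2-bromobenzaldehyde | O=Cc1cc(OCc2ccccc2)ccc1Br | starting material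
8 | diethyl succinate | CCOC(=O)CCC(=O)OCC | starting material
9 | (E)-4-[5-(benzyloxy)-2-bromophenyl]-3-(ethoxycarbonyl)but-3-enoic acid | OC(=O)C/C(C(=O)OCC)=C\c1cc(OCc2ccccc2)ccc1Br | intermediate
10 | ethyl 4-acetoxy-5-(benzyloxy)-8-bromo-2-naphthoate | CCOC(=O)c1cc(OC(C)=O)c2c(OCc3ccccc3)ccc(Br)c2c1 | intermediate
11 | ethyl 5-(benzyloxy)-8-bromo-4-hydroxy-2-naphthoate (not isolated) | CCOC(=O)c1cc(O)c2c(OCc3ccccc3)ccc(Br)c2c1 | intermediate
12 | ethyl 5-(benzyloxy)-4-hydroxy-2-naphthoate | CCOC(=O)c1cc(O)c2c(OCc3ccccc3)cccc2c1 | intermediate
13 | ethyl 5-(benzyloxy)-1-bromo-4-hydroxy-2-naphthoate | CCOC(=O)c1cc(O)c2c(OCc3ccccc3)cccc2c1Br | intermediate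
14 | ethyl 5-(benzyloxy)-1-bromo-4-methoxy-2-naphthoate (not isolated) | CCOC(=O)c1cc(OC)c2c(OCc3ccccc3)cccc2c1Br | intermediate
15 | 5-(benzyloxy)-1-bromo-4-methoxy-2-naphthoic acid | OC(=O)c1cc(OC)c2c(OCc3ccccc3)cccc2c1Br | intermediate
16 | 5-(benzyloxy)-1-bromo-4-methoxy-2-naphthoyl chloride (not isolated) | O=C(Cl)c1cc(OC)c2c(OCc3ccccc3)cccc2c1Br | intermediate
17 | 1,3-dimethylisoquinolin-8-yl 5-(benzyloxy)-1-bromo-4-methoxy-2-naphthoate | Cc1cc2cccc(OC(=O)c3cc(OC)c4c(OCc5ccccc5)cccc4c3Br)c2c(C)n1 | intermediate
18 | bridged biaryl lactone (C7–C1' bond, C8–O–C(=O)–C2' bridge; configurationally labile) | Cc1cc2ccc3-c4c(cc(OC)c5c(OCc6ccccc6)cccc45)C(=O)Oc3c2c(C)n1 | intermediate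
19 | (P)-7-[5-(benzyloxy)-2-(hydroxymethyl)-4-methoxynaphthalen-1-yl]-1,3-dimethylisoquinolin-8-ol | Cc1cc2ccc(-c3c(CO)cc(OC)c4c(OCc5ccccc5)cccc34)c(O)c2c(C)n1 | intermediate
20 | (P)-7-[5-(benzyloxy)-2-(chloromethyl)-4-methoxynaphthalen-1-yl]-1,3-dimethylisoquinolin-8-ol (kept as its hydrochloride) | Cc1cc2ccc(-c3c(CCl)cc(OC)c4c(OCc5ccccc5)cccc34)c(O)c2c(C)n1 | intermediate
21 | ent-dioncophylleine A, (M)-7-(5-hydroxy-4-methoxy-2-methylnaphthalen-1-yl)-1,3-dimethylisoquinolin-8-ol | COc1cc(C)c(-c2ccc3cc(C)nc(C)c3c2O)c2cccc(O)c12 | target

**Step count**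

Total: 13 steps. Longest linear sequence: 10 steps (steps 4 to 13, from 7).

**Steps most likely to fail**

1. Step 10. Oxidative addition at the hindered C1'–Br bond may be followed by hydrodebromination, or the aryl ester may be cleaved at 130 °C before the ring closes. The fallback sets out from 6 and from 14 (isolated here after the methylation stage of step 8) and comes back at 18. Compound 6 is converted in the flask into its O-boryl ester with HBpin, and this group steers an iridium-catalysed C–H borylation ([Ir(OMe)(cod)]2, 4,4'-di-tert-butyl-2,2'-bipyridine, B2pin2, THF, 80 °C) to the ortho position C7. Methanolysis of the O–B bond should give 1,3-dimethyl-7-(4,4,5,5-tetramethyl-1,3,2-dioxaborolan-2-yl)isoquinolin-8-ol F1. Suzuki–Miyaura coupling of F1 with 14 (Pd(OAc)2, SPhos, K3PO4, toluene/H2O, 100 °C) should give ethyl 5-(benzyloxy)-1-(8-hydroxy-1,3-dimethylisoquinolin-7-yl)-4-methoxy-2-naphthoate F2. Its phenol closes onto the neighbouring ester (p-TsOH cat., toluene, reflux) to give 18.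

2. Step 11. The chiral reagent may discriminate poorly between the two helimers (low atroposelectivity), or boron–nitrogen complexation may take the catalyst out of play. The fallback sets out from 18 and comes back at 19. Ring opening with sodium mentholate (one enantiomer, whichever favours the wanted axis; THF, −20 °C) is an atropo-diastereoselective cleavage under the same dynamic kinetic resolution. It should give menthyl 5-(benzyloxy)-1-(8-hydroxy-1,3-dimethylisoquinolin-7-yl)-4-methoxy-2-naphthoate F3 as a pair of atropo-diastereomers that can be separated by chromatography. Reduction of the ester with LiAlH4 (THF, 0 °C) gives 19.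

3. Step 12. If the nitrogen loses its proton during handling, the C8 phenol can displace the benzylic chloride intramolecularly and close a six-membered cyclic ether, which consumes the material and, being a bridged biaryl, loses the axial information. The fallback sets out from 19 and comes back at 21 without a benzylic halide. Acetylation of both hydroxyl groups (Ac2O, pyridine, DMAP cat.) gives (P)-{4-(benzyloxy)... } in full: (P)-[1-(8-acetoxy-1,3-dimethylisoquinolin-7-yl)-5-(benzyloxy)-4-methoxynaphthalen-2-yl]methyl acetate F4, in which the phenol is masked. Hydrogenolysis (H2, 10% Pd/C, EtOAc/AcOH) cleaves the naphthylmethyl acetate and the benzyl ether and should give (M)-7-(5-hydroxy-4-methoxy-2-methylnaphthalen-1-yl)-1,3-dimethylisoquinolin-8-yl acetate F5. Methanolysis (K2CO3, MeOH, rt) gives 21.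

**Further compounds**

F1 | step 10 | 1,3-dimethyl-7-(4,4,5,5-tetramethyl-1,3,2-dioxaborolan-2-yl)isoquinolin-8-ol | Cc1cc2ccc(B3OC(C)(C)C(C)(C)O3)c(O)c2c(C)n1
F2 | step 10 | ethyl 5-(benzyloxy)-1-(8-hydroxy-1,3-dimethylisoquinolin-7-yl)-4-methoxy-2-naphthoate | CCOC(=O)c1cc(OC)c2c(OCc3ccccc3)cccc2c1-c1ccc2cc(C)nc(C)c2c1O
F3 | step 11 | menthyl 5-(benzyloxy)-1-(8-hydroxy-1,3-dimethylisoquinolin-7-yl)-4-methoxy-2-naphthoate (P axis; menthyl group drawn without its configuration) | Cc1cc2ccc(-c3c(C(=O)OC5CC(C)CCC5C(C)C)cc(OC)c4c(OCc5ccccc5)cccc34)c(O)c2c(C)n1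
F4 | step 12 | (P)-[1-(8-acetoxy-1,3-dimethylisoquinolin-7-yl)-5-(benzyloxy)-4-methoxynaphthalen-2-yl]methyl acetate | Cc1cc2ccc(-c3c(COC(C)=O)cc(OC)c4c(OCc5ccccc5)cccc34)c(OC(C)=O)c2c(C)n1
F5 | step 12 | (M)-7-(5-hydroxy-4-methoxy-2-methylnaphthalen-1-yl)-1,3-dimethylisoquinolin-8-yl acetate | COc1cc(C)c(-c2ccc3cc(C)nc(C)c3c2OC(C)=O)c2cccc(O)c12
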